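(Its constants are assumed; the rest is arithmetic.)

A small charge of solid electrophile dissolves into a flask where nucleophile is being fed and free base stands ready.

    electrophile + nucleophile → acid set free + target (k1 = 5.25 × 10⁻⁴ M⁻¹ s⁻¹)
    nucleophile + acid set free ⇌ protonated nucleophile, settled at all times (K2 = 7100 M⁻¹)
    acid set free + free base ⇌ salt of the base (K3 = 3940 M⁻¹, k3 = 0.0108 M⁻¹ s⁻¹)
    electrophile + target → side product (k4 = 1.63 × 10⁻⁴ M⁻¹ s⁻¹)
    nucleophile + target ⇌ idle adduct, settled at all times (K5 = 100 M⁻¹)
    solid electrophile ⇌ electrophile, rate k6*(cs6 - [electrophile]) while solid is left; crystals form when [electrophile] > cs6 (cs6 = 38 mM, k6 = 3.55 × 10⁻⁵ s⁻¹)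

solid electrophile 0.058 M; nucleophile 0.104 M (fed, over 12 h); free base 0.0290 M; time 40 h

- part of the solid electrophile that has reacted (what has only dissolved counts as not reacted) at 40 h
- share of free nucleophile in free nucleophile and protonated nucleophile together, at 40 h

- percent here means solid electrophile units held: one side product counts as two
- what is said of target includes idle adduct
- solid electrophile is a solid; its amount is given per volume of the solution
- at the start none of the solid electrophile is in solution
- what has only dissolved of solid electrophile counts as not reacted
- run time (flask): 40 h

Take the settings one at a time, in fractions of the charge.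

Nucleophile first. Step 2 is kept at balance, while step 3 goes at its own finite rate; reckon for now that each coupling costs one nucleophile and its acid costs a second. Draw free nucleophile as a triangle: up to half of its charge at the end of the feed, then down towards nothing by 40 h. Its mean is a quarter of the charge, 0.0260 M.

Free base next. Acid held on nucleophile reaches the base with a half-life of about 113 h, forward step alone. That is longer than the run, so leave the base out.

Solid electrophile last. It arrives after a lag of 7.82 h. The charge stands above the solubility, a cap this reckoning does not hold.

Electrophile then decays as a pseudo-first-order species. Call the reach the rate constant of step 1 times the mean free nucleophile times the run time less the lag, 1.58.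

| Setting | Charge | Place in the reach |
|---|---|---|
| nucleophile | 0.104 M | in proportion |
| free base | 0.0290 M | none |
| solid electrophile | 0.058 M | none; its lag counts |

The unreacted part is the exponential of minus the reach, so the reacted part is 79.4 %. This reckoning gives no figure for the free share.

The forecast says 77 % reacted, a little lower, and 23 % free, holding that “the acid sits mostly on the nucleophile”.

The flask gives 76.0 % reacted and 24.3 % free. At 40.0 h it holds 0.0336 M of protonated nucleophile against 0.00643 M of salt of the base. The reach leaves 20.6 % unreacted, and the flask shows 24.0 % as electrophile with 0 % as solid. A neighbour charged with 0.042 M of nucleophile has its reach cut in proportion to 0.639, which leaves 52.8 % unreacted. That neighbour ends with 57.4 % as electrophile and 42.6 % reacted.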